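Take the south-east run, as a rough assumption, as the impulse response of the flask, and read ochre's final ring as a window average of that curve.

| setting | south-east | north-east | north-west | west | blue | green | ochre | violet | grey |
|---|---|---|---|---|---|---|---|---|---|
| substrate | 20 mM | 20 mM | 20 mM | 30 mM | 20 mM | 20 mM | 20 mM (fed, over 10 min) | 20 mM | 20 mM |
| activator | 1.3 equiv | 0.87 equiv | 2 equiv | 1.3 equiv | 1.30 equiv (in portions, 4, over 10 min) | 1.30 equiv | 1.30 equiv | 1.30 equiv (fed, over 1.0 min) | 1.30 equiv (fed, over 10 min) |
| remark | run made earlier | run made earlier | run made earlier | run made earlier | first portion at the start, last at 10 min | everything together at the start | all else is in the flask from the start; the feed brings no volume worth counting | all else is in the flask from the start; the feed brings no volume worth counting | all else is in the flask from the start; the feed brings no volume worth counting |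
| time |  |  |  |  | 12 min | 12 min | 12 min | 12 min | 12 min |

| run | time / min | ring / % |
|---|---|---|
| south-east | 1.50 | 19 |
| south-east | 4.00 | 33 |
| south-east | 8.00 | 32 |
| south-east | 12.0 | 16 |
| north-east | 1.50 | 15 |
| north-east | 4.00 | 28 |
| north-east | 8.00 | 23 |
| north-east | 12.0 | 14 |
| north-west | 1.00 | 15 |
| north-west | 2.00 | 32 |
| north-west | 5.00 | 40 |
| north-west | 12.0 | 12 |
| west | 3.00 | 34 |
| west | 6.00 | 36 |
| west | 10.0 | 19 |
| west | 12.0 | 15 |

(scatter of a reading: 2 percentage points)

- the earlier runs were read with a standard deviation of 2 percentage points

- which flask leads in amount of ring, in percent of the substrate charged ("all alike" within 1.5 percentage points) (blue / green / ochre / violet / grey / all alike)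
- how much ring is there at the end, in percent of the substrate charged: blue
- how much ring is there at the end, in percent of the substrate charged: green
- how much ring is there at the end, in percent of the substrate charged: ochre
- how much ring is there at the end, in percent of the substrate charged: violet
- how much ring is there at the end, in percent of the substrate charged: grey

1. I read 0.173 min⁻¹ from the last two south-east readings. This tail constant is the logarithm of their ratio over the time between them.

2. South-east has green's recipe, and it read 16% at 12.0 min. West, with 30 mM of substrate, read 34% at 3.00 min, more than the 27.4% that south-east interpolates to at that time, so the curve shifts with the charge, and 1.3 equiv of activator is no large excess. I still took a pseudo-first-order picture as a rough assumption: each slice of ochre's substrate follows the south-east curve from its own arrival. What follows is an estimate on that assumption, not a bound on ochre.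

3. Slices arrive steadily, so on that assumption ochre's ring at 12 min is the mean of that curve over ages 2.00 min to 12 min. At the young end, interpolation gave 21.8%.

4. For the ceiling, I held each stretch at its higher reading, which gave 32.6%.

5. For the floor, I took chords up to 8.00 min. The exponential tail integrates in closed form to the difference of the last two readings over the tail constant. The mean came to 27.7%.

6. The forecast named ochre: blue 22%, green 17%, ochre 27%, violet 18.5%, grey 23%. Its ground was that “substrate arrives into full activator, so formation stays strongest near the end”. Its ochre stood 0.70 points under my floor, and the readings scatter by 2 points.

7. The flasks gave blue 21.9%, green 16.2%, ochre 28.5%, violet 17.3%, grey 24.5%. Ochre leads and lies inside my bracket, though that bracket rests on an assumed curve. The forecast held within tolerance.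

    substrate + activator → activated form (k = 0.958 M⁻¹ s⁻¹)
    activated form → ring (k = 0.00615 s⁻¹)
    substrate + activated form → open dimer (k = 0.114 M⁻¹ s⁻¹)
    ring ⇌ isomer of the product (K = 22.5, k = 0.00407 s⁻¹)

In green, ring's forward half-life to the isomer of the product, 2.8 min at 0.551 min, is short against 12 min, and at the end ring is made at 0.246 of the rate it is used. In ochre, the tail constant alone would take 27.6% at 10.0 min down to 19.5%, yet the flask held 28.5%, with 15.6% of activated form against green's 2.12%. On green read at 30 min, the tail constant gives 0.716%. The computed flask holds 4.00%, beside 85.5% of isomer of the product.

The data were computed for substances that don't exist; noise was put on by code.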